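**Plan**

Locants: C1 = methyl-bearing fusion carbon, C2, C3, C4 = C(OH)(i-Pr), C5 = fusion CH, C6 = CH–O(aroyl), C7, C8 = C(OH)(CH3), C9=C10.
Retrosynthesis cuts, in order: the aryl ester at O–C6; the C5–C6 bond together with C4–O, through an isoxazoline; the C8–C9 bond and the C7–H/C8–O pattern (Sonogashira coupling, epoxy alcohol); C4–i-Pr and C1–CH3 on a cyclopentenone.
Enabling feature: the O–C4–C5–C6–O array across the fusion carbon of the cis-fused five/seven-membered ring system is a masked β-hydroxy ketone. This maps onto a nitrile oxide at C6 and the trisubstituted C4=C5 alkene of a cyclopentene, joined through quaternary C1 by the (Z)-C10=C9–C8–C7 arm.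
Forward: the cyclopentene is built first, then the chain; the seven-membered ring and the temporary isoxazoline close in one intramolecular (3+2) cycloaddition; N–O cleavage, reduction, acylation and desilylation finish.
Stereochemistry: C1 from catalyst-controlled conjugate methylation; C8 from Sharpless epoxidation; C4 and C5 from the tether-controlled cycloaddition (relay from C1); C6 from hydride delivery by the C4 hydroxyl.

Key step: step 12

Remark: 4-[(tert-butyldimethylsilyl)oxy]benzoic acid (26) is taken as a catalogue compound (otherwise one operation from 4-hydroxybenzoic acid: TBSCl/imidazole, then K2CO3/MeOH).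

**Step 1**
Reactants: 1 3-ethoxycyclopent-2-en-1-one; 2 ethynyltri(propan-2-yl)silane
Product: 5 3-{[tri(propan-2-yl)silyl]ethynyl}cyclopent-2-en-1-one, via lithium silylacetylide 3 (not isolated), via lithium alkoxide adduct 4 (not isolated)
Conditions: 2, n-BuLi, THF, −78 °C; add 1, −78 to 0 °C; then 2 M aq. HCl, rt
Reagents that add atoms: water, O
Why: Stork–Danheiser alkynylation, in which 1,2-addition of the acetylide to the vinylogous ester and acid hydrolysis with 1,3-carbonyl transposition should give the 3-alkynyl enone.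

**Step 2**
Reactants: 5 3-{[tri(propan-2-yl)silyl]ethynyl}cyclopent-2-en-1-one
Product: 7 (3R)-3-methyl-3-{[tri(propan-2-yl)silyl]ethynyl}cyclopent-1-en-1-yl trifluoromethanesulfonate, via bromomagnesium enolate 6 (not isolated)
Conditions: MeMgBr, Cu(OTf)2 (cat.), chiral N-mesityl-N'-(hydroxyalkyl)imidazolinium hexafluorophosphate (NHC precursor, cat.), Et2O, −30 °C; then Comins' reagent, THF, −30 °C to rt
Reagents that add atoms: methylmagnesium bromide, C[Mg]Br; Comins' reagent, FC(F)(F)S(=O)(=O)N(c1ccc(Cl)cn1)S(=O)(=O)C(F)(F)F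
Why: NHC–copper-catalysed enantioselective conjugate addition of a Grignard reagent to a cyclic enynone is expected to go 1,4 and build the methyl/alkynyl quaternary C1, with the face chosen by the ligand enantiomer, and the regiodefined enolate (C4–O, C4=C5) is O-triflated in the same flask.

**Step 3**
Reactants: 7 (3R)-3-methyl-3-{[tri(propan-2-yl)silyl]ethynyl}cyclopent-1-en-1-yl trifluoromethanesulfonate
Product: 8 triisopropyl{[(1R)-1-methyl-3-(propan-2-yl)cyclopent-2-en-1-yl]ethynyl}silane
Conditions: i-PrZnBr (THF solution), PdCl2(dppf) (5 mol%), THF, 40 °C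
Reagents that add atoms: isopropylzinc bromide, CC(C)[Zn]Br
Why: Negishi coupling of the enol triflate, in which the wide-bite-angle dppf ligand favours reductive elimination over β-hydride elimination so that the isopropyl group should arrive unrearranged at C4 while C1 is untouched.

**Step 4**
Reactants: 9 but-2-yn-1-ol
Product: 11 (2Z)-3-iodobut-2-en-1-ol, via cyclic alkenylaluminate 10 (not isolated)
Conditions: Red-Al [NaAlH2(OCH2CH2OMe)2], THF, 0 °C to rt; then I2, −78 to 0 °C
Reagents that add atoms: iodine, II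
Why: alkoxide-directed trans-hydroalumination places aluminium on C3 in a five-membered alanate, and iodinolysis with retention should give only the (Z)-iodide.

**Step 5**
Reactants: 8 triisopropyl{[(1R)-1-methyl-3-(propan-2-yl)cyclopent-2-en-1-yl]ethynyl}silane; 11 (2Z)-3-iodobut-2-en-1-ol
Product: 13 (2Z)-3-methyl-5-[(1R)-1-methyl-3-(propan-2-yl)cyclopent-2-en-1-yl]pent-2-en-4-yn-1-ol, via terminal alkyne 12 (not isolated)
Conditions: TBAF, THF, 0 °C to rt; then 11, PdCl2(PPh3)2 (3 mol%), CuI (6 mol%), i-Pr2NH, rt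
Reagents that add atoms: none
Why: fluoride desilylation followed in the same flask by Sonogashira coupling joins C9 to C8 with retention of the iodoalkene geometry and avoids isolating the volatile alkyne.

**Step 6**
Reactants: 13 (2Z)-3-methyl-5-[(1R)-1-methyl-3-(propan-2-yl)cyclopent-2-en-1-yl]pent-2-en-4-yn-1-ol
Product: 14 [(2R,3S)-3-methyl-3-{[(1R)-1-methyl-3-(propan-2-yl)cyclopent-2-en-1-yl]ethynyl}oxiran-2-yl]methanol
Conditions: Ti(OiPr)4, D-(−)-diethyl tartrate, t-BuOOH, 4 Å molecular sieves, CH2Cl2, −20 °C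
Reagents that add atoms: tert-butyl hydroperoxide, CC(C)(C)OO
Why: Sharpless asymmetric epoxidation, where the D-(−)-tartrate complex delivers oxygen to one face of the (Z)-trisubstituted allylic alcohol and so fixes the C8–O configuration under reagent control, while the ring alkene and the alkyne lack the directing hydroxyl.

**Step 7**
Reactants: 14 [(2R,3S)-3-methyl-3-{[(1R)-1-methyl-3-(propan-2-yl)cyclopent-2-en-1-yl]ethynyl}oxiran-2-yl]methanol
Product: 15 (3R)-3-methyl-5-[(1R)-1-methyl-3-(propan-2-yl)cyclopent-2-en-1-yl]pent-4-yne-1,3-diol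
Conditions: Red-Al [NaAlH2(OCH2CH2OMe)2], THF, −20 to 0 °C
Reagents that add atoms: none
Why: intramolecular hydride delivery from the O-bound aluminate to C2 of the 2,3-epoxy alcohol (our C7) should give the 1,3-diol and leave the C8–O bond, hence its configuration, intact.

**Step 8**
Reactants: 15 (3R)-3-methyl-5-[(1R)-1-methyl-3-(propan-2-yl)cyclopent-2-en-1-yl]pent-4-yne-1,3-diol
Product: 16 (3R,4Z)-3-methyl-5-[(1S)-1-methyl-3-(propan-2-yl)cyclopent-2-en-1-yl]pent-4-ene-1,3-diol
Conditions: H2 (1 atm), Lindlar catalyst (Pd on CaCO3 poisoned with Pb(OAc)2), quinoline, EtOAc, rt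
Reagents that add atoms: none
Why: Lindlar syn semi-hydrogenation should give the (Z)-C9=C10 alkene needed to fold the chain, the trisubstituted ring alkene being inert (the C1 descriptor changes only through CIP priorities).

**Step 9**
Reactants: 16 (3R,4Z)-3-methyl-5-[(1S)-1-methyl-3-(propan-2-yl)cyclopent-2-en-1-yl]pent-4-ene-1,3-diol
Product: 17 (3R,4Z)-3-methyl-5-[(1S)-1-methyl-3-(propan-2-yl)cyclopent-2-en-1-yl]-1,3-bis[(triethylsilyl)oxy]pent-4-ene
Conditions: TESOTf, 2,6-lutidine, CH2Cl2, −78 to 0 °C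
Reagents that add atoms: triethylsilyl trifluoromethanesulfonate, CC[Si](CC)(CC)OS(=O)(=O)C(F)(F)F
Why: silyl triflate with a hindered base silylates both the primary and the tertiary allylic hydroxyl without ionising the latter, so that the C8 oxygen cannot later direct the ketone reduction.

**Step 10**
Reactants: 17 (3R,4Z)-3-methyl-5-[(1S)-1-methyl-3-(propan-2-yl)cyclopent-2-en-1-yl]-1,3-bis[(triethylsilyl)oxy]pent-4-ene
Product: 18 (3R,4Z)-3-methyl-5-[(1S)-1-methyl-3-(propan-2-yl)cyclopent-2-en-1-yl]-3-[(triethylsilyl)oxy]pent-4-enal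
Conditions: (COCl)2, DMSO, CH2Cl2, −78 to −30 °C; then Et3N, −78 °C to rt
Reagents that add atoms: none
Why: under Swern conditions a primary triethylsilyl ether is cleaved and oxidised directly to the aldehyde, while the tertiary silyl ether should survive.

**Step 11**
Reactants: 18 (3R,4Z)-3-methyl-5-[(1S)-1-methyl-3-(propan-2-yl)cyclopent-2-en-1-yl]-3-[(triethylsilyl)oxy]pent-4-enal
Product: 19 oxime of 18 (either C=N geometry serves)
Conditions: NH2OH·HCl, pyridine, EtOH, rt
Reagents that add atoms: hydroxylamine hydrochloride, NO.Cl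
Why: oxime condensation under mildly buffered conditions, which should not eliminate the β-silyloxy group.

**Step 12**
Reactants: 19 oxime of 18
Product: 22 tricyclic 2-isoxazoline (1S,4R,5S,8R; ring O on C4; C=N carbon is C6; 8-OSiEt3), via hydroximoyl chloride 20 (not isolated), via nitrile oxide 21 (not isolated)
Conditions: aq. NaOCl, CH2Cl2, 0 °C to rt, high dilution (about 0.005 M), slow addition
Reagents that add atoms: none
Why: The oxime is chlorinated and dehydrochlorinated to nitrile oxide 21, whose C6≡N–O dipole adds in a concerted, suprafacial (3+2) cycloaddition across the C4=C5 bond of the cyclopentene; the closest known reaction type is the intramolecular nitrile oxide–alkene cycloaddition onto trisubstituted cycloalkenes. The C6–C5 bond closes the seven-membered carbocycle in the fused mode over the C10=C9–C8–C7–C6 arm, and the O–C4 bond closes the five-membered isoxazoline as a temporary ring. C5 and C4 are controlled by C1, because the arm can reach only the alkene face on which C10 stands, so C10, C6 and the C4 oxygen should end up syn on the cyclopentane (cis ring fusion), with C8 carried in unchanged. The regiochemistry (carbon to C5, oxygen to C4) is secured by the tether, since the reverse mode would need an eight-membered bridged ring, and it matches the usual preference of the dipole oxygen for the more substituted alkene carbon. The (Z)-C9=C10 bond cannot compete, as attack on it would need a four-membered ring or a bridgehead C=N, and high dilution should suppress dimerisation to the furoxan.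

**Step 13**
Reactants: 22 tricyclic 2-isoxazoline
Product: 24 (3R,3aR,6R,8aS)-3-hydroxy-6,8a-dimethyl-3-(propan-2-yl)-6-[(triethylsilyl)oxy]-2,3,3a,5,6,8a-hexahydroazulen-4(1H)-one, via β-hydroxy imine 23 (not isolated)
Conditions: Mo(CO)6, MeCN/H2O, 80 °C
Reagents that add atoms: water, O
Why: reductive N–O cleavage and in-situ imine hydrolysis unmask the β-hydroxy ketone under neutral conditions, which should spare the cis-alkene and the silyl ether and avoid retro-aldol cleavage or epimerisation at C5.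

**Step 14**
Reactants: 24 (3R,3aR,6R,8aS)-3-hydroxy-6,8a-dimethyl-3-(propan-2-yl)-6-[(triethylsilyl)oxy]-2,3,3a,5,6,8a-hexahydroazulen-4(1H)-one
Product: 25 (3R,3aS,4S,6R,8aS)-6,8a-dimethyl-3-(propan-2-yl)-6-[(triethylsilyl)oxy]-1,2,3,3a,4,5,6,8a-octahydroazulene-3,4-diol
Conditions: Me4NBH(OAc)3, MeCN/AcOH (1:1), −30 °C
Reagents that add atoms: none
Why: Evans–Saksena hydroxyl-directed reduction, in which the borohydride bound to the C4 oxygen can reach C6 only from the carbonyl face on the C4 side (the seven-membered ring cannot place C7 anti to C1), so H6 should enter anti to H5 and give the 6S carbinol.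

**Step 15**
Reactants: 25 (3R,3aS,4S,6R,8aS)-6,8a-dimethyl-3-(propan-2-yl)-6-[(triethylsilyl)oxy]-1,2,3,3a,4,5,6,8a-octahydroazulene-3,4-diol; 26 4-[(tert-butyldimethylsilyl)oxy]benzoic acid
Product: 27 (3R,3aS,4S,6R,8aS)-3-hydroxy-6,8a-dimethyl-3-(propan-2-yl)-6-[(triethylsilyl)oxy]-1,2,3,3a,4,5,6,8a-octahydroazulen-4-yl 4-[(tert-butyldimethylsilyl)oxy]benzoate
Conditions: DCC, DMAP, CH2Cl2, rt
Reagents that add atoms: none
Why: Steglich esterification should acylate only the secondary C6 hydroxyl, the tertiary C4 hydroxyl being inert and the C8 oxygen silylated.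

**Step 16**
Reactants: 27 silylated ester
Product: 28 (3R,3aS,4S,6R,8aS)-3,6-dihydroxy-6,8a-dimethyl-3-(propan-2-yl)-1,2,3,3a,4,5,6,8a-octahydroazulen-4-yl 4-hydroxybenzoate (target)
Conditions: TBAF, AcOH, THF, 0 °C to rt
Reagents that add atoms: none
Why: buffered fluoride should cleave the aryl silyl ether and the tertiary triethylsilyl ether in one operation without ester cleavage, acyl migration or ionisation of the tertiary allylic alcohol.

**Compound list**

1 | 3-ethoxycyclopent-2-en-1-one | CCOC1=CC(=O)CC1 | starting material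
2 | ethynyltri(propan-2-yl)silane | C#C[Si](C(C)C)(C(C)C)C(C)C | starting material
3 | lithium [tri(propan-2-yl)silyl]acetylide | [Li]C#C[Si](C(C)C)(C(C)C)C(C)C | intermediate (not isolated)
4 | lithium 3-ethoxy-1-{[tri(propan-2-yl)silyl]ethynyl}cyclopent-2-en-1-olate (racemic) | CCOC1=CC([O-])(C#C[Si](C(C)C)(C(C)C)C(C)C)CC1.[Li+] | intermediate (not isolated)
5 | 3-{[tri(propan-2-yl)silyl]ethynyl}cyclopent-2-en-1-one | O=C1C=C(C#C[Si](C(C)C)(C(C)C)C(C)C)CC1 | intermediate
6 | bromomagnesium (3R)-3-methyl-3-{[tri(propan-2-yl)silyl]ethynyl}cyclopent-1-en-1-olate | Br[Mg]OC1=C[C@](C)(C#C[Si](C(C)C)(C(C)C)C(C)C)CC1 | intermediate (not isolated)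
7 | (3R)-3-methyl-3-{[tri(propan-2-yl)silyl]ethynyl}cyclopent-1-en-1-yl trifluoromethanesulfonate | O=S(=O)(OC1=C[C@](C)(C#C[Si](C(C)C)(C(C)C)C(C)C)CC1)C(F)(F)F | intermediate
8 | triisopropyl{[(1R)-1-methyl-3-(propan-2-yl)cyclopent-2-en-1-yl]ethynyl}silane | CC(C)C1=C[C@](C)(C#C[Si](C(C)C)(C(C)C)C(C)C)CC1 | intermediate
9 | but-2-yn-1-ol | CC#CCO | starting material
10 | sodium cyclic alkenylaluminate (Al on C3, O-bound, two 2-methoxyethoxy ligands) | CC1=CCO[Al-]1(OCCOC)OCCOC.[Na+] | intermediate (not isolated)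
11 | (2Z)-3-iodobut-2-en-1-ol | C/C(I)=C/CO | intermediate
12 | (3R)-3-ethynyl-3-methyl-1-(propan-2-yl)cyclopent-1-ene | CC(C)C1=C[C@](C)(C#C)CC1 | intermediate (not isolated)
13 | (2Z)-3-methyl-5-[(1R)-1-methyl-3-(propan-2-yl)cyclopent-2-en-1-yl]pent-2-en-4-yn-1-ol | CC(C)C1=C[C@](C)(C#C/C(C)=C\CO)CC1 | intermediate
14 | [(2R,3S)-3-methyl-3-{[(1R)-1-methyl-3-(propan-2-yl)cyclopent-2-en-1-yl]ethynyl}oxiran-2-yl]methanol | CC(C)C1=C[C@](C)(C#C[C@]2(C)O[C@@H]2CO)CC1 | intermediate
15 | (3R)-3-methyl-5-[(1R)-1-methyl-3-(propan-2-yl)cyclopent-2-en-1-yl]pent-4-yne-1,3-diol | CC(C)C1=C[C@](C)(C#C[C@](C)(O)CCO)CC1 | intermediate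
16 | (3R,4Z)-3-methyl-5-[(1S)-1-methyl-3-(propan-2-yl)cyclopent-2-en-1-yl]pent-4-ene-1,3-diol | CC(C)C1=C[C@](C)(/C=C\[C@](C)(O)CCO)CC1 | intermediate
17 | (3R,4Z)-3-methyl-5-[(1S)-1-methyl-3-(propan-2-yl)cyclopent-2-en-1-yl]-1,3-bis[(triethylsilyl)oxy]pent-4-ene | CC(C)C1=C[C@](C)(/C=C\[C@](C)(O[Si](CC)(CC)CC)CCO[Si](CC)(CC)CC)CC1 | intermediate
18 | (3R,4Z)-3-methyl-5-[(1S)-1-methyl-3-(propan-2-yl)cyclopent-2-en-1-yl]-3-[(triethylsilyl)oxy]pent-4-enal | CC(C)C1=C[C@](C)(/C=C\[C@](C)(O[Si](CC)(CC)CC)CC=O)CC1 | intermediate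
19 | oxime of 18 | CC(C)C1=C[C@](C)(/C=C\[C@](C)(O[Si](CC)(CC)CC)CC=NO)CC1 | intermediate
20 | hydroximoyl chloride of 19 | CC(C)C1=C[C@](C)(/C=C\[C@](C)(O[Si](CC)(CC)CC)CC(Cl)=NO)CC1 | intermediate (not isolated)
21 | nitrile oxide (C6≡N–O) | CC(C)C1=C[C@](C)(/C=C\[C@](C)(O[Si](CC)(CC)CC)CC#[N+][O-])CC1 | intermediate (not isolated)
22 | tricyclic 2-isoxazoline, (1S,4R,5S,8R) in the plan's locants: cis-fused cyclopentane/cycloheptene (C9=C10), O–N=C bridging C4 (O) and C6 (C=N), 8-methyl-8-(triethylsilyloxy) | CC(C)[C@@]12CC[C@@]3(C)C=C[C@](C)(O[Si](CC)(CC)CC)CC(=NO1)[C@@H]23 | intermediate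
23 | β-hydroxy N–H ketimine (C6=NH, C4–OH) | CC(C)[C@]1(O)CC[C@@]2(C)C=C[C@](C)(O[Si](CC)(CC)CC)CC(=N)[C@@H]12 | intermediate (not isolated)
24 | (3R,3aR,6R,8aS)-3-hydroxy-6,8a-dimethyl-3-(propan-2-yl)-6-[(triethylsilyl)oxy]-2,3,3a,5,6,8a-hexahydroazulen-4(1H)-one | CC(C)[C@]1(O)CC[C@@]2(C)C=C[C@](C)(O[Si](CC)(CC)CC)CC(=O)[C@@H]12 | intermediate
25 | (3R,3aS,4S,6R,8aS)-6,8a-dimethyl-3-(propan-2-yl)-6-[(triethylsilyl)oxy]-1,2,3,3a,4,5,6,8a-octahydroazulene-3,4-diol | CC(C)[C@]1(O)CC[C@@]2(C)C=C[C@](C)(O[Si](CC)(CC)CC)C[C@H](O)[C@@H]12 | intermediate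
26 | 4-[(tert-butyldimethylsilyl)oxy]benzoic acid | CC(C)(C)[Si](C)(C)Oc1ccc(cc1)C(=O)O | starting material
27 | (3R,3aS,4S,6R,8aS)-3-hydroxy-6,8a-dimethyl-3-(propan-2-yl)-6-[(triethylsilyl)oxy]-1,2,3,3a,4,5,6,8a-octahydroazulen-4-yl 4-[(tert-butyldimethylsilyl)oxy]benzoate | CC(C)[C@]1(O)CC[C@@]2(C)C=C[C@](C)(O[Si](CC)(CC)CC)C[C@H](OC(=O)c3ccc(O[Si](C)(C)C(C)(C)C)cc3)[C@@H]12 | intermediate
28 | (3R,3aS,4S,6R,8aS)-3,6-dihydroxy-6,8a-dimethyl-3-(propan-2-yl)-1,2,3,3a,4,5,6,8a-octahydroazulen-4-yl 4-hydroxybenzoate | CC(C)[C@]1(O)CC[C@@]2(C)C=C[C@](C)(O)C[C@H](OC(=O)c3ccc(O)cc3)[C@@H]12 | target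

**Count**

Total steps: 16. Longest linear sequence: 15 (steps 1–3 and 5–16, from 1).

**Steps most likely to fail**

Step 12. The nitrile oxide may dimerise to the furoxan faster than it cyclises, because cycloaddition onto the hindered trisubstituted alkene through a seven-membered transition state can be slow. The fallback sets out from aldehyde 18 and closes the same C5–C6 bond by a Lewis-acid carbonyl-ene reaction. Me2AlCl (CH2Cl2, −78 °C) should make C6 attack C5 on the face of the arm with transfer of the syn hydrogen from C3, giving the ring-closed homoallylic alcohol with a C3=C4 alkene F7 (expected as the C6 epimer). Epoxidation directed by the C6 hydroxyl (VO(acac)2, t-BuOOH) should give the epoxide on the C6 face, the 3,4-epoxide F8. LiAlH4 opens it at the secondary C3 to the tertiary C4 alcohol, the 6-epi diol F9. Dess–Martin periodinane oxidises the secondary carbinol, and the fallback comes back to the route at ketone 24.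

Step 2. Facial discrimination may be poor with the small methyl Grignard on the five-membered enynone, and 1,6-addition or incomplete O-triflation may compete. The fallback sets out from 1 and reverses the order in which the two groups reach C1. MeLi followed by aqueous acid converts 1 into 3-methylcyclopent-2-en-1-one F1. NHC–copper-catalysed enantioselective conjugate addition of diisobutyl[1-(trimethylsilyl)ethenyl]aluminium (from ethynyltrimethylsilane and i-Bu2AlH; catalyst from CuCl2·2H2O and a chiral sulfonate-bearing imidazolinium salt) is followed by activation of the aluminium enolate with MeLi and triflation with Comins' reagent, giving (3R)-3-methyl-3-[1-(trimethylsilyl)ethenyl]cyclopent-1-en-1-yl trifluoromethanesulfonate F2. Negishi coupling as in step 3 gives the vinylsilane F3. Iododesilylation with N-iodosuccinimide gives the 1-iodoethenyl compound F4. Dehydroiodination with TBAF trihydrate in DMF gives alkyne 12, where the fallback comes back to the route (coupling with 11 as in step 5).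

Step 7. After epoxide opening, the propargylic aluminate may hydroaluminate the triple bond and lead to the (E)-alkene, or hydride may open the propargylic epoxide in the SN2' sense. The fallback sets out from 13 and removes the alkyne before the hydride step. Lindlar semi-hydrogenation of 13 gives the (2Z,4Z)-dienol F5. Sharpless epoxidation with D-(−)-diethyl tartrate, directed to the allylic alcohol double bond, gives the alkenyl epoxy alcohol F6. Red-Al opening at C2 then gives diol 16, where the fallback comes back to the route.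

**Further compounds**

F1 | step 2 | 3-methylcyclopent-2-en-1-one | CC1=CC(=O)CC1
F2 | step 2 | (3R)-3-methyl-3-[1-(trimethylsilyl)ethenyl]cyclopent-1-en-1-yl trifluoromethanesulfonate | O=S(=O)(OC1=C[C@](C)(C(=C)[Si](C)(C)C)CC1)C(F)(F)F
F3 | step 2 | trimethyl{1-[(1R)-1-methyl-3-(propan-2-yl)cyclopent-2-en-1-yl]ethenyl}silane | CC(C)C1=C[C@](C)(C(=C)[Si](C)(C)C)CC1
F4 | step 2 | (3R)-3-(1-iodoethenyl)-3-methyl-1-(propan-2-yl)cyclopent-1-ene | CC(C)C1=C[C@](C)(C(I)=C)CC1
F5 | step 7 | (2Z,4Z)-3-methyl-5-[(1S)-1-methyl-3-(propan-2-yl)cyclopent-2-en-1-yl]penta-2,4-dien-1-ol | CC(C)C1=C[C@](C)(/C=C\C(C)=C/CO)CC1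
F6 | step 7 | [(2R,3S)-3-methyl-3-{(Z)-2-[(1S)-1-methyl-3-(propan-2-yl)cyclopent-2-en-1-yl]ethenyl}oxiran-2-yl]methanol | CC(C)C1=C[C@](C)(/C=C\[C@]2(C)O[C@@H]2CO)CC1
F7 | step 12 | (3aR,4R,6R,8aS)-6,8a-dimethyl-3-(propan-2-yl)-6-[(triethylsilyl)oxy]-1,3a,4,5,6,8a-hexahydroazulen-4-ol | CC(C)C1=CC[C@@]2(C)C=C[C@](C)(O[Si](CC)(CC)CC)C[C@@H](O)[C@@H]12
F8 | step 12 | 3,4-epoxide of F7 (plan locants), oxygen on the ring face that carries C6 | CC(C)[C@]12O[C@H]1C[C@@]3(C)C=C[C@](C)(O[Si](CC)(CC)CC)C[C@@H](O)[C@@H]23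
F9 | step 12 | (3R,3aS,4R,6R,8aS)-6,8a-dimethyl-3-(propan-2-yl)-6-[(triethylsilyl)oxy]-1,2,3,3a,4,5,6,8a-octahydroazulene-3,4-diol (C6 epimer of 25) | CC(C)[C@]1(O)CC[C@@]2(C)C=C[C@](C)(O[Si](CC)(CC)CC)C[C@@H](O)[C@@H]12
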